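The runs were computed for substances that don't exist, noise included.

Start with the amounts. I take it that each substrate molecule uses one of partner, so the solid reagent can cover 200% of the pool of both substrates. That is more than the pool, so in this flask the pool is the limiting reagent.

| flask | left-handed substrate | right-handed substrate | solid reagent | remark | time |
|---|---|---|---|---|---|
| north-west | 0.25 M | 0.25 M | 4 equiv | the very flask that is asked about, followed so far |  |
| south | 0.17 M | 0.17 M | 4 equiv | run made earlier |  |
| flask | 0.25 M | 0.25 M | 4.00 equiv |  | 15 d |

- north-west (time / h: left-handed product / %): 3.00: 12; 6.00: 24; 10.0: 32; 15.0: 41; 25.0: 57; 40.0: 62
- south (time / d: left-handed product / %): 0.417: 32; 1.25: 59; 2.00: 64; 3.00: 64; 5.00: 60; 6.00: 63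

(scatter of a reading: 1.5 percentage points)

- partner is single-handed; left-handed substrate and right-handed substrate are mirror images of each other, charged as a racemate, each of them at the stated concentration
- given per volume of solution although it is solid: solid reagent
- at the start none of the solid reagent is in solution
- the reaction counts as stopped when no species that holds the left-handed substrate and right-handed substrate together changes by six tenths of a point or more over the second half of the time
- the handed part of partner does not stay in what it makes, so the products of the two hands are mirror images too
- what has gone into achiral form counts as reacted

- which holds at 15 d: what has brought the reaction to rest, or that it has not come to rest (for what has run out or reacted, a solid counts together with what of it has only dissolved) (forward and back rates have come level / the partner has run out first / all of the left-handed substrate has reacted / it is still moving)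
- the left-handed product standing at 15 d, as a percentage of the left-handed substrate and right-handed substrate together charged
- amount of left-handed product if the flask were left three thousand times as long, in percent of the left-handed substrate and right-handed substrate together charged

Call the left-handed share the left-handed product at rest per unit of pool that the partner can convert. The last four south readings average 62.7%. The north-west run ends at 62% after 40.0 h, from 0.25 M of each hand instead of 0.17 M, so that is a reading at a different concentration, and it agrees.

Mirror symmetry gives a second number. If the pool went wholly into the two products and they equilibrated, each would hold half of it, and that is the zero of the scale. The two ways part, so which one cheats? The south run reads 64% at 2.00 d and 63% at 6.00 d, against a scatter of 1.5 percentage points. I see no fall towards the zero, so I read the excess as kinetic control and distrust the symmetry here. My reckoning is that the substrates are consumed and 62.7% stands at 15 d and after the long wait.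

The forecast differs. It says it is still moving, with 61% at 15 d and 39% at the very end: “The plateau is therefore quasi-stationary”.

The flask gives 62.3% at 15 d, and 62.3% after the long wait, which is 23 points above the forecast's figure for the very end. The answer on what holds at 15 d is: all of the left-handed substrate has reacted. In the flask at 15.0 d, left-handed substrate stands at 0% and solid reagent at 46.0% of its own charge. With the pool as denominator, the share had promised 62.7%.

    partner + left-handed substrate → left-handed product (k = 3.50 × 10⁻⁴ L mol⁻¹ s⁻¹)
    partner + right-handed substrate → right-handed product (k = 1.40 × 10⁻⁴ L mol⁻¹ s⁻¹)
    left-handed substrate ⇌ achiral form (K = 0.0150, k = 6.50 × 10⁻⁴ s⁻¹)
    right-handed substrate ⇌ achiral form (K = 0.0150, k = 6.50 × 10⁻⁴ s⁻¹)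
    solid reagent ⇌ partner, rate k5*(cs5 - [partner]) while solid is left; crystals form when [partner] > cs5 (solubility = 0.100 M, k = 3.90 × 10⁻⁴ s⁻¹)
    achiral form → side product (k = 3.70 × 10⁻⁴ s⁻¹)

Now take the neighbour flask with 1.60 equiv of solid reagent. Its capacity is 80.0% of the pool, so the share gives 50.2%. The neighbour flask computes to 56.7%, which is 6.5 points above that reckoning, with both products together at 79.9%, side product at 19.9%, and 0.18% of its solid reagent still there, solid or dissolved.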